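(All constants stand for no real mixture; the result is computed.)

Start from the target: each one formed sets free one acid, and that acid takes up a second nucleophile, so each target costs two nucleophiles.

    electrophile + nucleophile ⇌ acid set free + target (K1 = 0.29, k1 = 6.9 L mol⁻¹ h⁻¹)
    nucleophile + acid set free ⇌ protonated nucleophile, settled at all times (K2 = 24000 L mol⁻¹)
    nucleophile + target ⇌ idle adduct, settled at all times (K3 = 2.3 L mol⁻¹)

- amber: electrophile 0.15 M (fed, over 6.0 h); nucleophile 1.50 equiv; time 12 h
- blue: electrophile 0.15 M (fed, over 6.0 h); nucleophile 3.00 equiv; time 12 h

- for target the idle adduct is counted in
- run time (amber): 12 h

- part of the electrophile that has reacted at the end, amber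
- part of the electrophile that has reacted at the end, blue
- what raising the equivalents of nucleophile from its lowest to its highest value here does to the part of the electrophile that has reacted (changes below 5 percentage points count as none) (it falls / no change / it rises)

Begin with the bench rule that a strong trap for the acid pulls an unfavourable step through. Add the first two steps into electrophile + two nucleophile ⇌ target + protonated nucleophile, and let Π be the product of their constants and the electrophile charge. Work in powers of ten:

log Π = −0.538 + 3.56 = 3.02

So Π is 1040, and the rule promises near completion. In amber, the half-life of electrophile by the forward rate of the first step, other concentrations as charged, is 0.45 h, short against 12 h, so reckon the end as a balance.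

Now find the border. Amber's 75.0 % is its ceiling, the equivalents of nucleophile over the 2 that each reacted electrophile costs. Blue's ceiling is 150 %. Amber stands below full conversion, so there nucleophile is the limiting reagent and the rule stops; blue stands above it.

Let x be the share reacted and b the free nucleophile per electrophile charged, and ignore free acid and idle adduct, so that Π·b·b = x·x/(1 − x). For amber, put x at the ceiling:

log b = (0.352 − 3.02) / 2 = −1.33

b = 0.0464

x = ceiling − b/2 = 72.7 %

For blue, the same count with idle adduct ignored puts b near 1.00, so x = 99.9 %. I therefore expect a rise of 27 percentage points, beyond the 5 points that counts.

The forecast differs from this reckoning on amber and on the trend. It gives 98.2 % (96.5 % to 99.2 %) for amber, 99.9 % (99.5 % to 100 %) for blue, and "no change", on the grounds that the nucleophile “traps the released acid so strongly”. The forecast's number is what one gets with the nucleophile held at its starting value.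

The simulation gives 72.5 % for amber and 99.8 % for blue, so the answer is "it rises", by 27 points. Amber ends 2.5 points under its ceiling of 75.0 %, with 2.9 % of its nucleophile still free. Take the neighbour of amber charged with 0.600 equiv of nucleophile: its ceiling is 30.0 %, and the flask gives 29.8 %. In that neighbour, 70 % of the electrophile stands unreacted at the end, with free nucleophile down to 1.8 % of its charge.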